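The constants are made up; the result is computed.

**The balance.** In each flask the charged starting material is conserved: it stands as itself, as target, as isomer of the product, as side product or as quenched substrate, so you need to know how it divides among these.

    target ⇌ isomer of the product (K1 = 1.8, k1 = 0.20 /h, Ea1 = 96.0 kJ/mol, ΔH1 = 9.00 kJ/mol)
    starting material → side product (k2 = 0.025 /h, Ea2 = 108 kJ/mol)
    starting material + protic impurity → quenched substrate (k3 = 43 /M/h, Ea3 = 63.0 kJ/mol)
    starting material + free catalyst → free catalyst + target (k4 = 1.5 /M/h, Ea4 = 75.0 kJ/mol)
    2 free catalyst → spent catalyst (k5 = 0.78 /M/h, Ea5 = 57.0 kJ/mol)
    (constants at 20 °C)

| flask | starting material | protic impurity | free catalyst | temperature | time | remark |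
|---|---|---|---|---|---|---|
| alder | 0.10 M | 0.0100 M | 15 mM | 20 °C | 4.0 d |  |
| cedar | 0.10 M | 0.0100 M | 15 mM | 5 °C | 4.0 d |  |
| larch | 0.10 M | 0.0100 M | 15 mM |  | 4.0 d | at 5 °C until 50 h, from then on at 20 °C |

- which flask leads in amount of target, in percent of the starting material charged ("all alike" within 1.5 percentage points) (alder / cedar / larch / all alike)
- how much target is there at the end, in percent of the starting material charged: alder
- how much target is there at the end, in percent of the starting material charged: cedar
- how much target is there at the end, in percent of the starting material charged: larch

- two of one species on the left: rate k times its square, two consumed each time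
- the list of constants is for 20 °C, to be carried to other temperatures by the activation energies and enthalpies

**First toll.** At 20 °C the protic impurity lasts 0.233 h against starting material at its charge, far shorter than the 21.1 h that starting material itself lasts. So I take 10.0% of the charge off the top, leaving 90.0% to divide.

**The number.** That remainder has two exits, both first order in it. Define the selectivity factor S as the catalytic step's rate constant times the charged free catalyst, divided by the side step's rate constant: S = 0.900. Of the starting material used, a share S/(S+1) heads for target, here 47.4%. The side step's activation energy is higher by 33.0 kJ/mol, so at 5 °C S grows to 1.87, a share of 65.1%.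

**Reading it.** The starting material's lifetime in alder is 21.1 h, and isomerisation relaxes in 3.21 h, shorter than that, so I let target keep 35.7% of what is made. For alder that gives 15.2%.

**One number?** It is not enough. In alder free catalyst has a first half-life of 42.7 h, so after one starting-material lifetime it stands at 0.670 of its charge. With S scaled by that, I reckon alder at 12.1%. In cedar starting material lives 152 h, longer than the 4.0 d allowed, so I count what reacts within the run. Free catalyst in cedar has a first half-life of 151 h, so at mid-run it stands at 0.759 of its charge. With S scaled by that, 41.2% of the remainder reacts, and I reckon target plus isomer at 21.8%. The equilibrium constant in cedar is 1.48, but isomerisation there relaxes in 24.9 h, which is shorter than the run by a factor of just 3.86, so I do not take the pair as equilibrated. For a steady feed into target, target holds 55.5% of the pair at the end, which puts cedar at 12.1%. Larch starts on cedar's S and ends on alder's, so I put it slightly above alder and commit to all alike.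

**The forecast.** It says all alike: alder 11.8% (11.2% to 12.4%), cedar 11.5% (10.8% to 12.2%), larch 12.1% (11.4% to 12.8%). Of the cold flask it holds that “a higher target share and incomplete equilibration offset this”.

**The flasks.** Alder ends at 12.1%, cedar at 11.6%, larch at 12.3%: all alike, a spread of 0.70 percentage points. Larch run with 0.0037 M of free catalyst has S = 0.222 at 20 °C, a share of 18.2%. That neighbour ends with 4.90% target, and its target plus isomer reads 18.7% of those two plus side product.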